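**Plan**

- Retrosynthesis: the 2‑OH is traced back to a silyl ether and the quinone to a 4‑methoxyphenol (oxidative demethylation). The arene is then cut at two ring bonds, C6(H)–C1(=O) and C5(OMe)–C4(=O), which releases methoxyacetylene and the four‑carbon unit C1–C2(O)–C3(docosyl)–C4.
- Enabling feature: C6H=C5(OMe) is an ynol ether at the alkyne oxidation level, nucleophilic at C6. C1, C2 and C4 all carry oxygen and C3 carries the chain, which is the pattern of a squaric‑acid‑derived cyclobutenone whose vinylketene has its electrophilic carbon at C1 and its α‑carbon at C4.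
- Forward: dimethyl squarate is mono‑reduced, silylated, and treated with the docosyl Grignard reagent with carbonyl transposition to give a 2‑methoxy‑3‑docosyl‑4‑silyloxycyclobutenone. Heating with methoxyacetylene (4π opening, [2+2], 4π opening, 6π closure) builds the only ring of the target, the six‑membered carbocycle, as a pentasubstituted phenol. Oxidation and desilylation give the quinone.
- The free hydroxyl and the methoxy group are differentiated from the start (silyl versus methyl), so no selective demethylation is needed.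
- Stereochemistry: the target has no stereocentre and no stereogenic double bond; the racemic centre of the cyclobutenone intermediates is erased in the key step.

Key step: step 5

Remark on the chemistry: dimethyl squarate, 1‑bromodocosane and chloroacetaldehyde dimethyl acetal are taken as the purchased materials. Methoxyacetylene is made fresh (step 4) because it is volatile and is not assumed to be on the shelf. Compounds 2, 3, 6, 7, 12 and 14 are racemic.

**Step 1**
Reactants: 1 dimethyl squarate (3,4‑dimethoxycyclobut‑3‑ene‑1,2‑dione)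
Product: 2 4‑hydroxy‑2,3‑dimethoxycyclobut‑2‑en‑1‑one (racemic)
Conditions: LiAlH(OtBu)3 (1.05 equiv), THF, −78 → −20 °C; aq. Rochelle salt, 0 °C (neutral work‑up)
Reagents that add atoms: none
Why: Chemoselective carbonyl 1,2‑reduction of a squarate diester with a hindered mono‑hydride reagent should stop at the hydroxy ketone, because the remaining carbonyl of the aluminium alkoxide is a deactivated vinylogous ester, and the neutral work‑up avoids acid‑induced loss of methanol; the new centre is racemic and is erased in step 5.

**Step 2**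
Reactants: 2 4‑hydroxy‑2,3‑dimethoxycyclobut‑2‑en‑1‑one
Product: 3 4‑(tert‑butyldimethylsilyloxy)‑2,3‑dimethoxycyclobut‑2‑en‑1‑one (racemic)
Conditions: TBSCl (1.2 equiv), imidazole (2 equiv), DMF, 0 °C → rt
Reagents that add atoms: tert‑butyldimethylsilyl chloride, CC(C)(C)[Si](C)(C)Cl
Why: Standard silyl ether formation on a secondary hydroxyl; the ether later keeps the oxygen from adding to the ketene and carries the future quinone 2‑OH through the route.

**Step 3**
Reactants: 3 4‑(tert‑butyldimethylsilyloxy)‑2,3‑dimethoxycyclobut‑2‑en‑1‑one; 4 1‑bromodocosane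
Product: 7 4‑(tert‑butyldimethylsilyloxy)‑3‑docosyl‑2‑methoxycyclobut‑2‑en‑1‑one (racemic), via docosylmagnesium bromide 5 (not isolated), via tertiary carbinol 6 (not isolated)
Conditions: (a) 4, Mg, THF, 45 °C; (b) 3, THF, −78 → −30 °C; (c) (CF3CO)2O, −78 → 0 °C, then H2O/NaHCO3
Reagents that add atoms: water, O
Why: Grignard 1,2‑addition to the only carbonyl of 3 gives carbinol 6 as its bromomagnesium alkoxide, and trifluoroacetylation ionises it to a methoxy‑stabilised cyclobutenyl cation that water captures at the oxocarbenium carbon with loss of methanol (1,3‑carbonyl transposition of a vinylogous ester adduct, Stork–Danheiser type, standard for squarate adducts); a competing conjugate addition–elimination at the β‑methoxy carbon would give the same constitution 7.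

**Step 4**
Reactants: 8 chloroacetaldehyde dimethyl acetal (2‑chloro‑1,1‑dimethoxyethane)
Product: 10 methoxyacetylene (methoxyethyne), via sodium methoxyacetylide 9 (not isolated)
Conditions: NaNH2 (3 equiv), liq. NH3, −33 °C; NH3 evaporated; sat. aq. NaCl, −20 °C; distilled into cold toluene and used at once
Reagents that add atoms: none
Why: Base‑induced double β‑elimination (methanol, then HCl) from the chloroacetal with excess NaNH2 is the standard preparation of alkoxyacetylenes and ends at the acetylide, which brine protonates to release the volatile ynol ether.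

**Step 5**
Reactants: 7 4‑(tert‑butyldimethylsilyloxy)‑3‑docosyl‑2‑methoxycyclobut‑2‑en‑1‑one; 10 methoxyacetylene
Product: 15 2‑(tert‑butyldimethylsilyloxy)‑3‑docosyl‑4,5‑dimethoxyphenol, via vinylketene 11 (not isolated), via vinylcyclobutenone 12 (not isolated), via dienylketene 13 (not isolated), via cyclohexadienone 14 (not isolated)
Conditions: 10 (3 equiv), toluene, sealed tube, argon, 80 °C then 110 °C
Reagents that add atoms: none
Why: Heating opens cyclobutenone 7 by 4π‑electrocyclic cleavage of its C1–C4 bond to vinylketene 11 (silyloxy group outward), and the ketene C=C then undergoes a polar [2+2] cycloaddition with ynol ether 10 in which the nucleophilic CH carbon bonds to the ketene carbonyl carbon and the methoxy‑bearing alkyne carbon bonds to the methoxy‑bearing α‑carbon, so both new ring C–C bonds arise in this one event and give the 4‑vinylcyclobutenone 12. A second 4π opening of 12 (cleaving the old ketene C–C bond) gives dienylketene 13, 6π‑disrotatory electrocyclisation closes the six‑membered carbocycle to dienone 14, and enolisation delivers phenol 15 with every atom of both partners retained. The closest known reaction type is the Danheiser benzannulation of cyclobutenones with alkoxyacetylenes. The transient four‑membered ring of 12 closes by [2+2] cycloaddition and the benzene ring by 6π electrocyclisation of a (Z)‑dienylketene. No stereocentre remains, since the racemic centres of 7, 12 and 14 are erased by ring opening and aromatisation. The selectivity needed is the orientation of the alkyne, secured by the matched polarity of ketene (electrophilic at the carbonyl carbon) and ynol ether (nucleophilic at CH); inward rotation of the vinyl group in 12 is secured by the outward preference of the donor methoxy group, and lactonisation of the ketene is blocked by the silyl ether.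

**Step 6**
Reactants: 15 2‑(tert‑butyldimethylsilyloxy)‑3‑docosyl‑4,5‑dimethoxyphenol
Product: 17 3‑docosyl‑2‑hydroxy‑5‑methoxy‑1,4‑benzoquinone, via silyloxyquinone 16 (not isolated)
Conditions: (NH4)2Ce(NO3)6 (2.2 equiv), MeCN–CH2Cl2–H2O, 0 °C; then AcOH–THF–H2O, rt
Reagents that add atoms: water, O
Why: Oxidative demethylation of a 4‑methoxyphenol to the p‑quinone (water adds at the methoxy‑bearing para carbon and methanol leaves) should give 16, whose silyl vinylogous ester is as labile as a silyl ester and is hydrolysed by aqueous acetic acid, while the conjugated 5‑methoxy group stays in place.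

**Compound list**

1 | dimethyl squarate (3,4‑dimethoxycyclobut‑3‑ene‑1,2‑dione) | COC1=C(OC)C(=O)C1=O | starting material
2 | 4‑hydroxy‑2,3‑dimethoxycyclobut‑2‑en‑1‑one (racemic) | O=C1C(OC)=C(OC)C1O | intermediate
3 | 4‑(tert‑butyldimethylsilyloxy)‑2,3‑dimethoxycyclobut‑2‑en‑1‑one (racemic) | O=C1C(OC)=C(OC)C1O[Si](C)(C)C(C)(C)C | intermediate
4 | 1‑bromodocosane | CCCCCCCCCCCCCCCCCCCCCCBr | starting material
5 | docosylmagnesium bromide | CCCCCCCCCCCCCCCCCCCCCC[Mg]Br | intermediate (not isolated)
6 | 4‑(tert‑butyldimethylsilyloxy)‑1‑docosyl‑2,3‑dimethoxycyclobut‑2‑en‑1‑ol (racemic diastereomer mixture; formed in step 3 as its bromomagnesium alkoxide) | CCCCCCCCCCCCCCCCCCCCCCC1(O)C(OC)=C(OC)C1O[Si](C)(C)C(C)(C)C | intermediate (not isolated)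
7 | 4‑(tert‑butyldimethylsilyloxy)‑3‑docosyl‑2‑methoxycyclobut‑2‑en‑1‑one (racemic) | CCCCCCCCCCCCCCCCCCCCCCC1=C(OC)C(=O)C1O[Si](C)(C)C(C)(C)C | intermediate
8 | chloroacetaldehyde dimethyl acetal (2‑chloro‑1,1‑dimethoxyethane) | COC(CCl)OC | starting material
9 | sodium methoxyacetylide | [Na+].[C-]#COC | intermediate (not isolated)
10 | methoxyacetylene (methoxyethyne) | C#COC | intermediate
11 | (E)‑4‑(tert‑butyldimethylsilyloxy)‑3‑docosyl‑2‑methoxybuta‑1,3‑dien‑1‑one (vinylketene) | O=C=C(OC)/C(CCCCCCCCCCCCCCCCCCCCCC)=C/O[Si](C)(C)C(C)(C)C | intermediate (not isolated)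
12 | 4‑[(E)‑2‑(tert‑butyldimethylsilyloxy)‑1‑docosylethenyl]‑3,4‑dimethoxycyclobut‑2‑en‑1‑one (racemic) | O=C1C=C(OC)C1(OC)/C(CCCCCCCCCCCCCCCCCCCCCC)=C/O[Si](C)(C)C(C)(C)C | intermediate (not isolated)
13 | (3Z,5E)‑6‑(tert‑butyldimethylsilyloxy)‑5‑docosyl‑3,4‑dimethoxyhexa‑1,3,5‑trien‑1‑one (dienylketene) | O=C=C/C(OC)=C(OC)\C(CCCCCCCCCCCCCCCCCCCCCC)=C\O[Si](C)(C)C(C)(C)C | intermediate (not isolated)
14 | 6‑(tert‑butyldimethylsilyloxy)‑5‑docosyl‑3,4‑dimethoxycyclohexa‑2,4‑dien‑1‑one (racemic) | O=C1C=C(OC)C(OC)=C(CCCCCCCCCCCCCCCCCCCCCC)C1O[Si](C)(C)C(C)(C)C | intermediate (not isolated)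
15 | 2‑(tert‑butyldimethylsilyloxy)‑3‑docosyl‑4,5‑dimethoxyphenol | CCCCCCCCCCCCCCCCCCCCCCc1c(OC)c(OC)cc(O)c1O[Si](C)(C)C(C)(C)C | intermediate
16 | 2‑(tert‑butyldimethylsilyloxy)‑3‑docosyl‑5‑methoxycyclohexa‑2,5‑diene‑1,4‑dione | CCCCCCCCCCCCCCCCCCCCCCC1=C(O[Si](C)(C)C(C)(C)C)C(=O)C=C(OC)C1=O | intermediate (not isolated)
17 | 3‑docosyl‑2‑hydroxy‑5‑methoxy‑1,4‑benzoquinone | CCCCCCCCCCCCCCCCCCCCCCC1=C(O)C(=O)C=C(OC)C1=O | target

**Totals and risks**

Total step count: 6. Longest linear sequence: 5 steps (steps 1, 2, 3, 5, 6); step 4 is a one‑step side branch.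

The three steps most likely to fail:

Step 5. Bimolecular capture of the electron‑rich vinylketene by the volatile ynol ether may be slower than reclosure, ketene dimerisation or thermal polymerisation of the alkyne. The fallback sets out from 7 and 10 and comes back to the route at 17; it makes the same two ring bonds in two separate known operations. Desilylation of 7 (HF·pyridine, THF, 0 °C) should give 3‑docosyl‑4‑hydroxy‑2‑methoxycyclobut‑2‑en‑1‑one F1, and Dess–Martin oxidation should give 3‑docosyl‑4‑methoxycyclobut‑3‑ene‑1,2‑dione F2. Lithium methoxyacetylide F3, made from 10 with n‑BuLi in THF at −78 °C, should add to the more electrophilic carbonyl of F2 (the one next to the methoxy‑bearing carbon, which is not a vinylogous ester) to give 2‑docosyl‑4‑hydroxy‑3‑methoxy‑4‑(methoxyethynyl)cyclobut‑2‑en‑1‑one F4. Moore ring expansion of F4 in refluxing toluene should give 3‑docosyl‑2,5‑dimethoxy‑1,4‑benzoquinone F5. Selective hydrolysis of its alkyl‑flanked, twisted 2‑methoxy group with aqueous HClO4 in dioxane, the behaviour expected of 2,5‑dimethoxy‑3‑alkylbenzoquinones, should return 17.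

Step 3. The basic Grignard reagent may deprotonate or eliminate at the silyloxy‑bearing α‑carbon instead of adding, or the silyl ether may be lost during the acid‑induced transposition. The fallback sets out from 1 and 4 (through 5) and comes back to the route at 6; it attaches the chain before the ring hydroxyl exists. Addition of 5 to dimethyl squarate 1 (THF, −78 °C), which has no acidic C–H, should give 4‑docosyl‑4‑hydroxy‑2,3‑dimethoxycyclobut‑2‑en‑1‑one F6. 1,2‑Reduction of its vinylogous‑ester carbonyl with (i‑Bu)2AlH at −78 °C (Rochelle‑salt work‑up) should give 1‑docosyl‑2,3‑dimethoxycyclobut‑2‑ene‑1,4‑diol F7. Selective silylation of the secondary hydroxyl (TBSCl, imidazole, DMF) gives carbinol 6 as the free alcohol, which (CF3CO)2O and then water carry on to 7 as in the last stage of step 3.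

Step 6. The electron‑rich ring may be over‑oxidised, or water may attack the silyloxy‑bearing carbon (ortho‑quinone pathway) in competition with the methoxy‑bearing para carbon. The fallback sets out from 15 and comes back to the route at 17. Two‑electron dearomatisation with PhI(OAc)2 in methanol at 0 °C should give the quinone monoketal 2‑(tert‑butyldimethylsilyloxy)‑3‑docosyl‑4,4,5‑trimethoxycyclohexa‑2,5‑dien‑1‑one F8, in which the para position is fixed by methanol capture. Aqueous acetic acid then hydrolyses both the ketal and the silyl ether to 17.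

**Further compounds**

F1 | step 5 | 3‑docosyl‑4‑hydroxy‑2‑methoxycyclobut‑2‑en‑1‑one | CCCCCCCCCCCCCCCCCCCCCCC1=C(OC)C(=O)C1O
F2 | step 5 | 3‑docosyl‑4‑methoxycyclobut‑3‑ene‑1,2‑dione | CCCCCCCCCCCCCCCCCCCCCCC1=C(OC)C(=O)C1=O
F3 | step 5 | lithium methoxyacetylide | [Li]C#COC
F4 | step 5 | 2‑docosyl‑4‑hydroxy‑3‑methoxy‑4‑(methoxyethynyl)cyclobut‑2‑en‑1‑one | CCCCCCCCCCCCCCCCCCCCCCC1=C(OC)C(O)(C#COC)C1=O
F5 | step 5 | 3‑docosyl‑2,5‑dimethoxy‑1,4‑benzoquinone | CCCCCCCCCCCCCCCCCCCCCCC1=C(OC)C(=O)C=C(OC)C1=O
F6 | step 3 | 4‑docosyl‑4‑hydroxy‑2,3‑dimethoxycyclobut‑2‑en‑1‑one | CCCCCCCCCCCCCCCCCCCCCCC1(O)C(OC)=C(OC)C1=O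
F7 | step 3 | 1‑docosyl‑2,3‑dimethoxycyclobut‑2‑ene‑1,4‑diol | CCCCCCCCCCCCCCCCCCCCCCC1(O)C(OC)=C(OC)C1O
F8 | step 6 | 2‑(tert‑butyldimethylsilyloxy)‑3‑docosyl‑4,4,5‑trimethoxycyclohexa‑2,5‑dien‑1‑one | CCCCCCCCCCCCCCCCCCCCCCC1=C(O[Si](C)(C)C(C)(C)C)C(=O)C=C(OC)C1(OC)OC
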